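## Retrosynthetic overview

1. Target ⇒ central CH=CH (hydrogenation with debenzylation, triple acetylation and desilylation as the last operations) ⇒ Julia–Kocienski union of two C15 bicycles: a tetrazolyl sulfone (7S half) and an aldehyde (7R half).
2. 7S half: tertiary alcohol from α-face epoxidation and hydride opening of a 7-methylidene ester. 7R half: equatorial MeMgBr addition to a 7-ketone.
3. Each bicycle comes from one Me3SiOTf-triggered diepoxide cascade: ring A first (7-endo epoxonium formation), then ring B (C–C closure by an allylsilane or a silyl enol ether).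
4. Both (S,S,S)-diepoxides come from Shi epoxidation of dienes built from ethyl (4E)-5,9-dimethyldeca-4,8-dienoate by crossed Claisen condensation with one isolated batch of the lithium enolate of tert-butyl acetate.
5. The dienoate comes from a C6 bromide and acetylide, then zirconium-catalysed carboalumination/iodination, then Negishi coupling with a C3 zinc homoenolate.

**Assumption:** the SMILES is taken literally, so the two bicyclic halves are epimers at the acetoxy-bearing quaternary carbon; "ent-Shi ketone" means the L-fructose-derived enantiomer of the Shi epoxidation ketone; the central alkene, which is hydrogenated later, is drawn E but carried as an E/Z mixture.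

**Locants used in names:** decahydro-1-benzoxepine numbering, O1, C2 (CMe2), C3 (CH–O), C4, C5, C5a (C–CH3), C6 (CH carrying the one-carbon arm), C7, C8, C9, C9a (CH–O). Ring A is the oxepane, ring B the cyclohexane.

## Route

**Step 1**
Reactants: 1 5-bromo-2-methylpent-2-ene; 2 lithium acetylide–ethylenediamine complex
Product: 3 6-methylhept-5-en-1-yne
Conditions: DMSO, 10 → 25 °C
Reagents that add atoms: none
Why: SN2 alkylation of the acetylide by the primary homoallylic bromide in a dipolar aprotic solvent gives the terminal alkyne without touching the trisubstituted alkene.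

**Step 2**
Reactants: 3 6-methylhept-5-en-1-yne
Product: 5 (1E)-1-iodo-2,6-dimethylhepta-1,5-diene, via alkenylalane 4 (not isolated)
Conditions: Me3Al (2 equiv), Cp2ZrCl2 (0.25 equiv), CH2Cl2, 0 → 23 °C; then I2, THF, −30 → 0 °C
Reagents that add atoms: trimethylaluminium, C[Al](C)C; iodine, [I][I]
Why: Negishi zirconium-catalysed carboalumination adds CH3 and Al syn across the terminal alkyne with CH3 on the internal carbon, and iodinolysis of the C–Al bond with retention fixes the E trisubstituted alkene.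

**Step 3**
Reactants: 5 (1E)-1-iodo-2,6-dimethylhepta-1,5-diene; 6 ethyl 3-iodopropanoate
Product: 8 ethyl (4E)-5,9-dimethyldeca-4,8-dienoate, via zinc homoenolate 7 (not isolated)
Conditions: 6, Zn dust (activated with Me3SiCl), THF, 35 °C; then 5, Pd(PPh3)4 (4 mol %), THF, 23 → 45 °C
Reagents that add atoms: none
Why: Negishi sp2–sp3 cross-coupling of the ester-bearing organozinc proceeds with retention of alkene geometry and tolerates the ester.

**Step 4**
Reactants: 9 tert-butyl acetate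
Product: 10 lithium 1-(tert-butoxy)ethen-1-olate (lithium enolate of tert-butyl acetate, isolated as a white solid)
Conditions: LiN(iPr)2 (1.0 equiv), hexane, −78 °C; then volatiles removed in vacuo, 25 °C; solid stored under Ar
Reagents that add atoms: lithium diisopropylamide, CC(C)N([Li])C(C)C
Why: Irreversible kinetic ester enolisation by the hindered amide base gives a lithium enolate that does not self-condense and is stable as a solvent-free solid under argon, so one batch serves both Claisen condensations; no stereocentre is formed.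

**Step 5**
Reactants: 8 ethyl (4E)-5,9-dimethyldeca-4,8-dienoate; 10 lithium 1-(tert-butoxy)ethen-1-olate
Product: 11 tert-butyl (6E)-7,11-dimethyl-3-oxododeca-6,10-dienoate
Conditions: 10 (2.2 equiv), THF, −78 → 0 °C; then AcOH
Reagents that add atoms: none
Why: Crossed Claisen condensation in which the preformed, non-self-condensing lithium enolate acylates the ethyl ester and a second equivalent of 10 deprotonates the β-keto ester, which drives the equilibrium.

**Step 6**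
Reactants: 11 tert-butyl (6E)-7,11-dimethyl-3-oxododeca-6,10-dienoate
Product: 13 tert-butyl (2Z,6E)-3-[(diethoxyphosphoryl)oxy]-7,11-dimethyldodeca-2,6,10-trienoate, via sodium enolate 12 (not isolated)
Conditions: NaH, Et2O, 0 °C; then ClP(O)(OEt)2, 0 → 23 °C
Reagents that add atoms: diethyl chlorophosphate, CCOP(=O)(Cl)OCC
Why: O-phosphorylation of the sodium-chelated Z enolate (Weiler enol phosphate synthesis) places the phosphate cis to the ester.

**Step 7**
Reactants: 13 tert-butyl (2Z,6E)-3-[(diethoxyphosphoryl)oxy]-7,11-dimethyldodeca-2,6,10-trienoate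
Product: 14 tert-butyl (2Z,6E)-7,11-dimethyl-3-[(trimethylsilyl)methyl]dodeca-2,6,10-trienoate
Conditions: Me3SiCH2MgCl (2 equiv), Ni(acac)2 (5 mol %), THF, 0 → 23 °C
Reagents that add atoms: (trimethylsilyl)methylmagnesium chloride, C[Si](C)(C)C[Mg]Cl
Why: Nickel-catalysed Kumada-type coupling of the enol phosphate occurs with retention, giving the Z allylsilane whose CH2SiMe3 is cis to the ester, while the hindered tert-butyl ester is not attacked.

**Step 8**
Reactants: 14 tert-butyl (2Z,6E)-7,11-dimethyl-3-[(trimethylsilyl)methyl]dodeca-2,6,10-trienoate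
Product: 15 tert-butyl (2Z)-5-[(2S,3S)-3-{2-[(2S)-3,3-dimethyloxiran-2-yl]ethyl}-3-methyloxiran-2-yl]-3-[(trimethylsilyl)methyl]pent-2-enoate
Conditions: ent-Shi ketone (0.3 equiv per alkene), Oxone (2KHSO5·KHSO4·K2SO4), K2CO3, Bu4NHSO4 (cat.), MeCN–CH2(OMe)2 / aq. Na2B4O7 buffer (pH 10.5), 0 °C
Reagents that add atoms: potassium peroxymonosulfate, [K+].[O-]S(=O)(=O)OO
Why: Shi asymmetric epoxidation, in which the chiral dioxirane epoxidises only the two electron-rich trisubstituted alkenes through a spiro transition state, the ent-ketone giving S at every epoxide stereocentre, while the ester-conjugated alkene is inert.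

**Step 9**
Reactants: 15 tert-butyl (2Z)-5-[(2S,3S)-3-{2-[(2S)-3,3-dimethyloxiran-2-yl]ethyl}-3-methyloxiran-2-yl]-3-[(trimethylsilyl)methyl]pent-2-enoate
Product: 17 tert-butyl (3S,5aS,6R,9aS)-3-hydroxy-2,2,5a-trimethyl-7-methylidenedecahydro-1-benzoxepine-6-carboxylate, via trimethylsilyl ether 16 (not isolated)
Conditions: Me3SiOTf (0.3 equiv), 2,6-di-tert-butyl-4-methylpyridine (0.5 equiv), CH2Cl2, −78 °C; then 1 M HCl, THF, 0 °C
Reagents that add atoms: none
Why: Silyl-triflate-triggered tandem oxa/carbacyclisation in which the silyl-activated terminal epoxide is opened at its tertiary carbon by the internal epoxide oxygen (7-endo, ring A), the epoxonium ion is opened with inversion at its tertiary carbon by C2 of the allylsilane through a chair transition state (ring B, trans fusion, equatorial ester), and loss of Me3Si+ leaves the exocyclic methylene, so C3 and C9a keep the epoxide configurations and C5a is set by the anti opening.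

**Step 10**
Reactants: 17 tert-butyl (3S,5aS,6R,9aS)-3-hydroxy-2,2,5a-trimethyl-7-methylidenedecahydro-1-benzoxepine-6-carboxylate
Product: 18 tert-butyl (3S,5aS,6S,7S,9aS)-3-hydroxy-2,2,5a-trimethyloctahydro-2H-spiro[1-benzoxepine-7,2'-oxirane]-6-carboxylate (oxirane oxygen trans to the 5a-methyl)
Conditions: mCPBA, NaHCO3, CH2Cl2, 0 °C
Reagents that add atoms: 3-chloroperoxybenzoic acid, OOC(=O)c1cccc(Cl)c1
Why: Prilezhaev epoxidation from the α face, anti to the axial 5a-methyl that shields the β face of the exocyclic alkene, puts the oxirane oxygen equatorial (7S).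

**Step 11**
Reactants: 18 tert-butyl (3S,5aS,6S,7S,9aS)-3-hydroxy-2,2,5a-trimethyloctahydro-2H-spiro[1-benzoxepine-7,2'-oxirane]-6-carboxylate
Product: 19 (3S,5aS,6R,7S,9aS)-6-(hydroxymethyl)-2,2,5a,7-tetramethyldecahydro-1-benzoxepine-3,7-diol
Conditions: LiAlH4, THF, 0 → 65 °C; then H2O
Reagents that add atoms: none
Why: Hydride opens the spiro-epoxide by SN2 attack at its unhindered CH2, leaving the oxygen on C7 (equatorial OH, axial methyl, 7S), and reduces the tert-butyl ester to the primary alcohol.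

**Step 12**
Reactants: 19 (3S,5aS,6R,7S,9aS)-6-(hydroxymethyl)-2,2,5a,7-tetramethyldecahydro-1-benzoxepine-3,7-diol
Product: 20 (3S,5aS,6S,7S,9aS)-2,2,5a,7-tetramethyl-6-{[(1-phenyl-1H-tetrazol-5-yl)sulfanyl]methyl}decahydro-1-benzoxepine-3,7-diol
Conditions: 1-phenyl-1H-tetrazole-5-thiol, PPh3, DIAD, THF, 0 → 23 °C
Reagents that add atoms: 1-phenyl-1H-tetrazole-5-thiol, Sc1nnnn1-c1ccccc1
Why: Mitsunobu thioetherification in which only the primary carbinol is activated and displaced (SN2) by the acidic thiol, the neopentylic secondary and the tertiary hydroxyl being too hindered to react.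

**Step 13**
Reactants: 20 (3S,5aS,6S,7S,9aS)-2,2,5a,7-tetramethyl-6-{[(1-phenyl-1H-tetrazol-5-yl)sulfanyl]methyl}decahydro-1-benzoxepine-3,7-diol
Product: 21 1-phenyl-5-({[(3S,5aS,6S,7S,9aS)-2,2,5a,7-tetramethyl-3,7-bis(triethylsilyloxy)decahydro-1-benzoxepin-6-yl]methyl}sulfanyl)-1H-tetrazole
Conditions: Et3SiOTf (3 equiv), 2,6-lutidine, CH2Cl2, 0 → 23 °C
Reagents that add atoms: triethylsilyl trifluoromethanesulfonate, CC[Si](CC)(CC)OS(=O)(=O)C(F)(F)F
Why: The silyl triflate with a hindered pyridine base silylates both the hindered secondary and the tertiary hydroxyl, removing acidic protons and nucleophilic oxygens before the carbanion chemistry.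

**Step 14**
Reactants: 21 1-phenyl-5-({[(3S,5aS,6S,7S,9aS)-2,2,5a,7-tetramethyl-3,7-bis(triethylsilyloxy)decahydro-1-benzoxepin-6-yl]methyl}sulfanyl)-1H-tetrazole
Product: 22 1-phenyl-5-({[(3S,5aS,6S,7S,9aS)-2,2,5a,7-tetramethyl-3,7-bis(triethylsilyloxy)decahydro-1-benzoxepin-6-yl]methyl}sulfonyl)-1H-tetrazole
Conditions: mCPBA (2.5 equiv), NaHCO3, CH2Cl2, 0 → 23 °C
Reagents that add atoms: 3-chloroperoxybenzoic acid, OOC(=O)c1cccc(Cl)c1
Why: Peracid oxidation of the sulfide through the sulfoxide gives the sulfone, no alkene being present and the bicarbonate buffer protecting the silyl ethers.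

**Step 15**
Reactants: 8 ethyl (4E)-5,9-dimethyldeca-4,8-dienoate
Product: 23 ethyl 3-[(2S,3S)-3-{2-[(2S)-3,3-dimethyloxiran-2-yl]ethyl}-3-methyloxiran-2-yl]propanoate
Conditions: ent-Shi ketone (0.3 equiv per alkene), Oxone (2KHSO5·KHSO4·K2SO4), K2CO3, Bu4NHSO4 (cat.), MeCN–CH2(OMe)2 / aq. Na2B4O7 buffer (pH 10.5), 0 °C
Reagents that add atoms: potassium peroxymonosulfate, [K+].[O-]S(=O)(=O)OO
Why: Shi asymmetric epoxidation as in step 8 sets the three epoxide stereocentres (all S) under reagent control, the ester being stable at this pH and temperature.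

**Step 16**
Reactants: 23 ethyl 3-[(2S,3S)-3-{2-[(2S)-3,3-dimethyloxiran-2-yl]ethyl}-3-methyloxiran-2-yl]propanoate; 10 lithium 1-(tert-butoxy)ethen-1-olate
Product: 24 tert-butyl 5-[(2S,3S)-3-{2-[(2S)-3,3-dimethyloxiran-2-yl]ethyl}-3-methyloxiran-2-yl]-3-oxopentanoate
Conditions: 10 (2.2 equiv), THF, −78 → −20 °C; then AcOH
Reagents that add atoms: none
Why: Crossed Claisen condensation as in step 5, the ester enolate not opening the trisubstituted epoxides at low temperature.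

**Step 17**
Reactants: 24 tert-butyl 5-[(2S,3S)-3-{2-[(2S)-3,3-dimethyloxiran-2-yl]ethyl}-3-methyloxiran-2-yl]-3-oxopentanoate
Product: 25 tert-butyl (2Z)-3-{[tert-butyl(dimethyl)silyl]oxy}-5-[(2S,3S)-3-{2-[(2S)-3,3-dimethyloxiran-2-yl]ethyl}-3-methyloxiran-2-yl]pent-2-enoate
Conditions: tBuMe2SiOTf, Et3N, CH2Cl2, −78 → 0 °C
Reagents that add atoms: tert-butyldimethylsilyl trifluoromethanesulfonate, CC(C)(C)[Si](C)(C)OS(=O)(=O)C(F)(F)F
Why: Soft enolisation and O-silylation of the β-keto ester gives the Z β-silyloxy enoate, which removes the acidic protons and defines C2 as the π-nucleophile, the amine-buffered silyl triflate leaving the epoxides intact.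

**Step 18**
Reactants: 25 tert-butyl (2Z)-3-{[tert-butyl(dimethyl)silyl]oxy}-5-[(2S,3S)-3-{2-[(2S)-3,3-dimethyloxiran-2-yl]ethyl}-3-methyloxiran-2-yl]pent-2-enoate
Product: 27 tert-butyl (3S,5aS,6S,9aS)-3-hydroxy-2,2,5a-trimethyl-7-oxodecahydro-1-benzoxepine-6-carboxylate, via trimethylsilyl ether 26 (not isolated)
Conditions: Me3SiOTf (1.1 equiv), 2,6-di-tert-butyl-4-methylpyridine (1.5 equiv), CH2Cl2, −78 °C; then 1 M HCl, THF, 0 °C
Reagents that add atoms: none
Why: Tandem oxa/carbacyclisation as in step 9, here ended by Mukaiyama-type C-alkylation of the silyl enol ether, whose silyl group is lost to give the C7 ketone, with C3, C5a and C9a arising as in step 9 and the epimerisable ester at C6 settling equatorial.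

**Step 19**
Reactants: 27 tert-butyl (3S,5aS,6S,9aS)-3-hydroxy-2,2,5a-trimethyl-7-oxodecahydro-1-benzoxepine-6-carboxylate
Product: 28 tert-butyl (3S,5aS,6S,9aS)-3-(benzyloxy)-2,2,5a-trimethyl-7-oxodecahydro-1-benzoxepine-6-carboxylate
Conditions: 2-benzyloxy-1-methylpyridinium triflate, MgO, PhCF3, 83 °C
Reagents that add atoms: 2-(benzyloxy)-1-methylpyridin-1-ium trifluoromethanesulfonate, C[n+]1ccccc1OCc1ccccc1.[O-]S(=O)(=O)C(F)(F)F
Why: Thermal benzyl transfer from the pyridinium salt (Dudley benzylation) etherifies the hindered secondary alcohol under neutral conditions, so the β-keto ester is not alkylated.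

**Step 20**
Reactants: 28 tert-butyl (3S,5aS,6S,9aS)-3-(benzyloxy)-2,2,5a-trimethyl-7-oxodecahydro-1-benzoxepine-6-carboxylate
Product: 29 (3S,5aS,6R,7R,9aS)-3-(benzyloxy)-6-(hydroxymethyl)-2,2,5a-trimethyldecahydro-1-benzoxepin-7-ol (major C7 epimer)
Conditions: LiAlH4, THF, 0 → 65 °C; then H2O
Reagents that add atoms: none
Why: Hydride reduction of ketone and ester gives the 1,3-diol, attack on the ketone from the α face away from the axial 5a-methyl giving mainly the axial 7R alcohol, a centre that is removed again in step 22.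

**Step 21**
Reactants: 29 (3S,5aS,6R,7R,9aS)-3-(benzyloxy)-6-(hydroxymethyl)-2,2,5a-trimethyldecahydro-1-benzoxepin-7-ol
Product: 30 (3S,5aS,6R,7R,9aS)-3-(benzyloxy)-2,2,5a-trimethyl-6-{[(triethylsilyl)oxy]methyl}decahydro-1-benzoxepin-7-ol
Conditions: Et3SiCl (1.05 equiv), imidazole, CH2Cl2, −20 °C
Reagents that add atoms: chlorotriethylsilane, CC[Si](Cl)(CC)CC
Why: Kinetically selective silylation of the primary hydroxyl, the axial secondary hydroxyl being too hindered for the silyl chloride at low temperature.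

**Step 22**
Reactants: 30 (3S,5aS,6R,7R,9aS)-3-(benzyloxy)-2,2,5a-trimethyl-6-{[(triethylsilyl)oxy]methyl}decahydro-1-benzoxepin-7-ol
Product: 31 (3S,5aS,6R,9aS)-3-(benzyloxy)-2,2,5a-trimethyl-6-{[(triethylsilyl)oxy]methyl}octahydro-1-benzoxepin-7(2H)-one
Conditions: Dess–Martin periodinane, CH2Cl2, 0 → 23 °C
Reagents that add atoms: none
Why: Dess–Martin oxidation of the secondary alcohol regenerates the C7 ketone under near-neutral conditions without β-elimination of the silyloxy group or epimerisation at C6.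

**Step 23**
Reactants: 31 (3S,5aS,6R,9aS)-3-(benzyloxy)-2,2,5a-trimethyl-6-{[(triethylsilyl)oxy]methyl}octahydro-1-benzoxepin-7(2H)-one
Product: 32 (3S,5aS,6R,7R,9aS)-3-(benzyloxy)-2,2,5a,7-tetramethyl-6-{[(triethylsilyl)oxy]methyl}decahydro-1-benzoxepin-7-ol
Conditions: MeMgBr (3 equiv), THF, −78 → 0 °C; then H2O
Reagents that add atoms: methylmagnesium bromide, C[Mg]Br
Why: Grignard 1,2-addition in which axial approach is blocked by the syn-axial 5a-methyl, so the methyl enters equatorially from the α face and the new tertiary hydroxyl is axial (7R), the epimer of the centre made in step 11.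

**Step 24**
Reactants: 32 (3S,5aS,6R,7R,9aS)-3-(benzyloxy)-2,2,5a,7-tetramethyl-6-{[(triethylsilyl)oxy]methyl}decahydro-1-benzoxepin-7-ol
Product: 33 (3S,5aS,6R,7R,9aS)-3-(benzyloxy)-2,2,5a,7-tetramethyl-7-[(triethylsilyl)oxy]-6-{[(triethylsilyl)oxy]methyl}decahydro-1-benzoxepine
Conditions: Et3SiOTf, 2,6-lutidine, CH2Cl2, 0 → 23 °C
Reagents that add atoms: triethylsilyl trifluoromethanesulfonate, CC[Si](CC)(CC)OS(=O)(=O)C(F)(F)F
Why: Silyl triflate/2,6-lutidine silylates the hindered axial tertiary alcohol, which prevents retro-aldol cleavage of the β-oxygenated aldehyde to come.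

**Step 25**
Reactants: 33 (3S,5aS,6R,7R,9aS)-3-(benzyloxy)-2,2,5a,7-tetramethyl-7-[(triethylsilyl)oxy]-6-{[(triethylsilyl)oxy]methyl}decahydro-1-benzoxepine
Product: 34 (3S,5aS,6S,7R,9aS)-3-(benzyloxy)-2,2,5a,7-tetramethyl-7-[(triethylsilyl)oxy]decahydro-1-benzoxepine-6-carbaldehyde
Conditions: (COCl)2, DMSO, CH2Cl2, −78 → −30 °C; then Et3N, −78 → 0 °C
Reagents that add atoms: none
Why: Under Swern conditions the primary triethylsilyl ether is cleaved selectively and the alkoxysulfonium ion formed in situ collapses to the aldehyde on addition of base, the tertiary silyl ether and benzyl ether being untouched and the equatorial formyl group keeping the C6 configuration.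

**Step 26**
Reactants: 22 1-phenyl-5-({[(3S,5aS,6S,7S,9aS)-2,2,5a,7-tetramethyl-3,7-bis(triethylsilyloxy)decahydro-1-benzoxepin-6-yl]methyl}sulfonyl)-1H-tetrazole; 34 (3S,5aS,6S,7R,9aS)-3-(benzyloxy)-2,2,5a,7-tetramethyl-7-[(triethylsilyl)oxy]decahydro-1-benzoxepine-6-carbaldehyde
Product: 36 (3S,5aS,6S,7S,9aS)-6-[(E)-2-{(3S,5aS,6S,7R,9aS)-3-(benzyloxy)-2,2,5a,7-tetramethyl-7-[(triethylsilyl)oxy]decahydro-1-benzoxepin-6-yl}ethenyl]-2,2,5a,7-tetramethyl-3,7-bis[(triethylsilyl)oxy]decahydro-1-benzoxepine, via potassium sulfonyl carbanion 35 (not isolated)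
Conditions: 22, KN(SiMe3)2 (1.1 equiv), THF, −78 °C; then 34, −78 → 23 °C
Reagents that add atoms: none
Why: Julia–Kocienski olefination in which the sulfonyl carbanion adds to the aldehyde and Smiles rearrangement with loss of SO2 and the tetrazolyl oxide gives the central alkene, whose geometry is irrelevant because it is hydrogenated, no stereocentre being touched.

**Step 27**
Reactants: 36 (3S,5aS,6S,7S,9aS)-6-[(E)-2-{(3S,5aS,6S,7R,9aS)-3-(benzyloxy)-2,2,5a,7-tetramethyl-7-[(triethylsilyl)oxy]decahydro-1-benzoxepin-6-yl}ethenyl]-2,2,5a,7-tetramethyl-3,7-bis[(triethylsilyl)oxy]decahydro-1-benzoxepine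
Product: 37 (3S,5aS,6S,7S,9aS)-6-[(E)-2-{(3S,5aS,6S,7R,9aS)-3-(benzyloxy)-7-hydroxy-2,2,5a,7-tetramethyldecahydro-1-benzoxepin-6-yl}ethenyl]-2,2,5a,7-tetramethyldecahydro-1-benzoxepine-3,7-diol
Conditions: Bu4NF (6 equiv), THF, 23 → 45 °C
Reagents that add atoms: none
Why: Fluoride cleaves all three Si–O bonds (strong Si–F bond) and leaves the benzyl ether and the alkene intact.

**Step 28**
Reactants: 37 (3S,5aS,6S,7S,9aS)-6-[(E)-2-{(3S,5aS,6S,7R,9aS)-3-(benzyloxy)-7-hydroxy-2,2,5a,7-tetramethyldecahydro-1-benzoxepin-6-yl}ethenyl]-2,2,5a,7-tetramethyldecahydro-1-benzoxepine-3,7-diol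
Product: 38 (3S,5aS,6S,7S,9aS)-6-[(E)-2-{(3S,5aS,6S,7R,9aS)-7-acetoxy-3-(benzyloxy)-2,2,5a,7-tetramethyldecahydro-1-benzoxepin-6-yl}ethenyl]-2,2,5a,7-tetramethyldecahydro-1-benzoxepine-3,7-diyl diacetate
Conditions: Ac2O (10 equiv), DMAP (0.5 equiv), Et3N, toluene, 70 °C
Reagents that add atoms: acetic anhydride, CC(=O)OC(C)=O
Why: DMAP-catalysed acylation under forcing conditions esterifies the secondary and both hindered tertiary hydroxyls, the fourth oxygen being masked as its benzyl ether.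

**Step 29**
Reactants: 38 (3S,5aS,6S,7S,9aS)-6-[(E)-2-{(3S,5aS,6S,7R,9aS)-7-acetoxy-3-(benzyloxy)-2,2,5a,7-tetramethyldecahydro-1-benzoxepin-6-yl}ethenyl]-2,2,5a,7-tetramethyldecahydro-1-benzoxepine-3,7-diyl diacetate
Product: 39 (3S,5aS,6S,7S,9aS)-6-{2-[(3S,5aS,6S,7R,9aS)-7-acetoxy-3-hydroxy-2,2,5a,7-tetramethyldecahydro-1-benzoxepin-6-yl]ethyl}-2,2,5a,7-tetramethyldecahydro-1-benzoxepine-3,7-diyl diacetate (CNP0169816.2)
Conditions: H2 (4 atm), 10% Pd/C, EtOAc–EtOH, 23 °C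
Reagents that add atoms: none
Why: Heterogeneous hydrogenation saturates the disubstituted alkene and hydrogenolyses the benzyl ether in one operation, the acetates being inert and no new stereocentre being formed.

## Compound list

1 | 5-bromo-2-methylpent-2-ene | CC(C)=CCCBr | starting material
2 | lithium acetylide–ethylenediamine complex | [Li]C#C.NCCN | starting material
3 | 6-methylhept-5-en-1-yne | CC(C)=CCCC#C | intermediate
4 | [(1E)-2,6-dimethylhepta-1,5-dien-1-yl]dimethylalane | C[Al](C)/C=C(\C)CCC=C(C)C | intermediate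
5 | (1E)-1-iodo-2,6-dimethylhepta-1,5-diene | I/C=C(\C)CCC=C(C)C | intermediate
6 | ethyl 3-iodopropanoate | CCOC(=O)CCI | starting material
7 | (3-ethoxy-3-oxopropyl)zinc iodide | CCOC(=O)CC[Zn]I | intermediate
8 | ethyl (4E)-5,9-dimethyldeca-4,8-dienoate | CCOC(=O)CC/C=C(\C)CCC=C(C)C | intermediate
9 | tert-butyl acetate | CC(=O)OC(C)(C)C | starting material
10 | lithium 1-(tert-butoxy)ethen-1-olate | [Li]OC(=C)OC(C)(C)C | intermediate
11 | tert-butyl (6E)-7,11-dimethyl-3-oxododeca-6,10-dienoate | CC(C)(C)OC(=O)CC(=O)CC/C=C(\C)CCC=C(C)C | intermediate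
12 | sodium (2Z,6E)-1-(tert-butoxy)-7,11-dimethyl-1-oxododeca-2,6,10-trien-3-olate | [Na]O/C(CC/C=C(\C)CCC=C(C)C)=C\C(=O)OC(C)(C)C | intermediate
13 | tert-butyl (2Z,6E)-3-[(diethoxyphosphoryl)oxy]-7,11-dimethyldodeca-2,6,10-trienoate | CCOP(=O)(OCC)O/C(CC/C=C(\C)CCC=C(C)C)=C\C(=O)OC(C)(C)C | intermediate
14 | tert-butyl (2Z,6E)-7,11-dimethyl-3-[(trimethylsilyl)methyl]dodeca-2,6,10-trienoate | C[Si](C)(C)C/C(CC/C=C(\C)CCC=C(C)C)=C\C(=O)OC(C)(C)C | intermediate
15 | tert-butyl (2Z)-5-[(2S,3S)-3-{2-[(2S)-3,3-dimethyloxiran-2-yl]ethyl}-3-methyloxiran-2-yl]-3-[(trimethylsilyl)methyl]pent-2-enoate | C[Si](C)(C)C/C(CC[C@@H]1O[C@@]1(C)CC[C@@H]1OC1(C)C)=C\C(=O)OC(C)(C)C | intermediate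
16 | tert-butyl (3S,5aS,6R,9aS)-2,2,5a-trimethyl-7-methylidene-3-[(trimethylsilyl)oxy]decahydro-1-benzoxepine-6-carboxylate | C[Si](C)(C)O[C@H]1CC[C@]2(C)[C@H](CCC(=C)[C@H]2C(=O)OC(C)(C)C)OC1(C)C | intermediate
17 | tert-butyl (3S,5aS,6R,9aS)-3-hydroxy-2,2,5a-trimethyl-7-methylidenedecahydro-1-benzoxepine-6-carboxylate | O[C@H]1CC[C@]2(C)[C@H](CCC(=C)[C@H]2C(=O)OC(C)(C)C)OC1(C)C | intermediate
18 | tert-butyl (3S,5aS,6S,7S,9aS)-3-hydroxy-2,2,5a-trimethyloctahydro-2H-spiro[1-benzoxepine-7,2'-oxirane]-6-carboxylate | O[C@H]1CC[C@]2(C)[C@H](CC[C@]3(OC3)[C@H]2C(=O)OC(C)(C)C)OC1(C)C | intermediate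
19 | (3S,5aS,6R,7S,9aS)-6-(hydroxymethyl)-2,2,5a,7-tetramethyldecahydro-1-benzoxepine-3,7-diol | O[C@H]1CC[C@]2(C)[C@H](CC[C@](C)(O)[C@H]2CO)OC1(C)C | intermediate
20 | (3S,5aS,6S,7S,9aS)-2,2,5a,7-tetramethyl-6-{[(1-phenyl-1H-tetrazol-5-yl)sulfanyl]methyl}decahydro-1-benzoxepine-3,7-diol | O[C@H]1CC[C@]2(C)[C@H](CC[C@](C)(O)[C@H]2CSc2nnnn2-c2ccccc2)OC1(C)C | intermediate
21 | 1-phenyl-5-({[(3S,5aS,6S,7S,9aS)-2,2,5a,7-tetramethyl-3,7-bis(triethylsilyloxy)decahydro-1-benzoxepin-6-yl]methyl}sulfanyl)-1H-tetrazole | CC[Si](CC)(CC)O[C@H]1CC[C@]2(C)[C@H](CC[C@](C)(O[Si](CC)(CC)CC)[C@H]2CSc2nnnn2-c2ccccc2)OC1(C)C | intermediate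
22 | 1-phenyl-5-({[(3S,5aS,6S,7S,9aS)-2,2,5a,7-tetramethyl-3,7-bis(triethylsilyloxy)decahydro-1-benzoxepin-6-yl]methyl}sulfonyl)-1H-tetrazole | CC[Si](CC)(CC)O[C@H]1CC[C@]2(C)[C@H](CC[C@](C)(O[Si](CC)(CC)CC)[C@H]2CS(=O)(=O)c2nnnn2-c2ccccc2)OC1(C)C | intermediate
23 | ethyl 3-[(2S,3S)-3-{2-[(2S)-3,3-dimethyloxiran-2-yl]ethyl}-3-methyloxiran-2-yl]propanoate | CCOC(=O)CC[C@@H]1O[C@@]1(C)CC[C@@H]1OC1(C)C | intermediate
24 | tert-butyl 5-[(2S,3S)-3-{2-[(2S)-3,3-dimethyloxiran-2-yl]ethyl}-3-methyloxiran-2-yl]-3-oxopentanoate | CC(C)(C)OC(=O)CC(=O)CC[C@@H]1O[C@@]1(C)CC[C@@H]1OC1(C)C | intermediate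
25 | tert-butyl (2Z)-3-{[tert-butyl(dimethyl)silyl]oxy}-5-[(2S,3S)-3-{2-[(2S)-3,3-dimethyloxiran-2-yl]ethyl}-3-methyloxiran-2-yl]pent-2-enoate | CC(C)(C)[Si](C)(C)O/C(CC[C@@H]1O[C@@]1(C)CC[C@@H]1OC1(C)C)=C\C(=O)OC(C)(C)C | intermediate
26 | tert-butyl (3S,5aS,6S,9aS)-2,2,5a-trimethyl-7-oxo-3-[(trimethylsilyl)oxy]decahydro-1-benzoxepine-6-carboxylate | C[Si](C)(C)O[C@H]1CC[C@]2(C)[C@H](CCC(=O)[C@H]2C(=O)OC(C)(C)C)OC1(C)C | intermediate
27 | tert-butyl (3S,5aS,6S,9aS)-3-hydroxy-2,2,5a-trimethyl-7-oxodecahydro-1-benzoxepine-6-carboxylate | O[C@H]1CC[C@]2(C)[C@H](CCC(=O)[C@H]2C(=O)OC(C)(C)C)OC1(C)C | intermediate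
28 | tert-butyl (3S,5aS,6S,9aS)-3-(benzyloxy)-2,2,5a-trimethyl-7-oxodecahydro-1-benzoxepine-6-carboxylate | c1ccccc1CO[C@H]1CC[C@]2(C)[C@H](CCC(=O)[C@H]2C(=O)OC(C)(C)C)OC1(C)C | intermediate
29 | (3S,5aS,6R,7R,9aS)-3-(benzyloxy)-6-(hydroxymethyl)-2,2,5a-trimethyldecahydro-1-benzoxepin-7-ol | c1ccccc1CO[C@H]1CC[C@]2(C)[C@H](CC[C@@H](O)[C@H]2CO)OC1(C)C | intermediate
30 | (3S,5aS,6R,7R,9aS)-3-(benzyloxy)-2,2,5a-trimethyl-6-{[(triethylsilyl)oxy]methyl}decahydro-1-benzoxepin-7-ol | c1ccccc1CO[C@H]1CC[C@]2(C)[C@H](CC[C@@H](O)[C@H]2CO[Si](CC)(CC)CC)OC1(C)C | intermediate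
31 | (3S,5aS,6R,9aS)-3-(benzyloxy)-2,2,5a-trimethyl-6-{[(triethylsilyl)oxy]methyl}octahydro-1-benzoxepin-7(2H)-one | c1ccccc1CO[C@H]1CC[C@]2(C)[C@H](CCC(=O)[C@H]2CO[Si](CC)(CC)CC)OC1(C)C | intermediate
32 | (3S,5aS,6R,7R,9aS)-3-(benzyloxy)-2,2,5a,7-tetramethyl-6-{[(triethylsilyl)oxy]methyl}decahydro-1-benzoxepin-7-ol | c1ccccc1CO[C@H]1CC[C@]2(C)[C@H](CC[C@@](C)(O)[C@H]2CO[Si](CC)(CC)CC)OC1(C)C | intermediate
33 | (3S,5aS,6R,7R,9aS)-3-(benzyloxy)-2,2,5a,7-tetramethyl-7-[(triethylsilyl)oxy]-6-{[(triethylsilyl)oxy]methyl}decahydro-1-benzoxepine | c1ccccc1CO[C@H]1CC[C@]2(C)[C@H](CC[C@@](C)(O[Si](CC)(CC)CC)[C@H]2CO[Si](CC)(CC)CC)OC1(C)C | intermediate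
34 | (3S,5aS,6S,7R,9aS)-3-(benzyloxy)-2,2,5a,7-tetramethyl-7-[(triethylsilyl)oxy]decahydro-1-benzoxepine-6-carbaldehyde | c1ccccc1CO[C@H]1CC[C@]2(C)[C@H](CC[C@@](C)(O[Si](CC)(CC)CC)[C@H]2C=O)OC1(C)C | intermediate
35 | potassium salt of the α-sulfonyl carbanion of 22 | CC[Si](CC)(CC)O[C@H]1CC[C@]2(C)[C@H](CC[C@](C)(O[Si](CC)(CC)CC)[C@H]2[CH-]S(=O)(=O)c2nnnn2-c2ccccc2)OC1(C)C.[K+] | intermediate
36 | (3S,5aS,6S,7S,9aS)-6-[(E)-2-{(3S,5aS,6S,7R,9aS)-3-(benzyloxy)-2,2,5a,7-tetramethyl-7-[(triethylsilyl)oxy]decahydro-1-benzoxepin-6-yl}ethenyl]-2,2,5a,7-tetramethyl-3,7-bis[(triethylsilyl)oxy]decahydro-1-benzoxepine | CC[Si](CC)(CC)O[C@H]1CC[C@]2(C)[C@H](CC[C@](C)(O[Si](CC)(CC)CC)[C@H]2/C=C/[C@H]2[C@]3(C)CC[C@H](OCc4ccccc4)C(C)(C)O[C@H]3CC[C@@]2(C)O[Si](CC)(CC)CC)OC1(C)C | intermediate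
37 | (3S,5aS,6S,7S,9aS)-6-[(E)-2-{(3S,5aS,6S,7R,9aS)-3-(benzyloxy)-7-hydroxy-2,2,5a,7-tetramethyldecahydro-1-benzoxepin-6-yl}ethenyl]-2,2,5a,7-tetramethyldecahydro-1-benzoxepine-3,7-diol | O[C@H]1CC[C@]2(C)[C@H](CC[C@](C)(O)[C@H]2/C=C/[C@H]2[C@]3(C)CC[C@H](OCc4ccccc4)C(C)(C)O[C@H]3CC[C@@]2(C)O)OC1(C)C | intermediate
38 | (3S,5aS,6S,7S,9aS)-6-[(E)-2-{(3S,5aS,6S,7R,9aS)-7-acetoxy-3-(benzyloxy)-2,2,5a,7-tetramethyldecahydro-1-benzoxepin-6-yl}ethenyl]-2,2,5a,7-tetramethyldecahydro-1-benzoxepine-3,7-diyl diacetate | CC(=O)O[C@H]1CC[C@]2(C)[C@H](CC[C@](C)(OC(C)=O)[C@H]2/C=C/[C@H]2[C@]3(C)CC[C@H](OCc4ccccc4)C(C)(C)O[C@H]3CC[C@@]2(C)OC(C)=O)OC1(C)C | intermediate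
39 | (3S,5aS,6S,7S,9aS)-6-{2-[(3S,5aS,6S,7R,9aS)-7-acetoxy-3-hydroxy-2,2,5a,7-tetramethyldecahydro-1-benzoxepin-6-yl]ethyl}-2,2,5a,7-tetramethyldecahydro-1-benzoxepine-3,7-diyl diacetate (CNP0169816.2) | CC(=O)O[C@H]1CC[C@]2(C)[C@H](CC[C@](C)(OC(C)=O)[C@H]2CC[C@H]2[C@]3(C)CC[C@H](O)C(C)(C)O[C@H]3CC[C@@]2(C)OC(C)=O)OC1(C)C | target

## Step count

Total step count: 29.
Longest linear sequence: 18 steps (steps 1–3, 15–25, 26–29). The other branch (steps 5–14) runs in parallel and gives a 17-step path from 1 to 39. Step 4 is a one-step side branch that supplies enolate 10 to steps 5 and 16.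

## Steps most likely to fail, with fallbacks

**Step 9** (cascade ended by the ester-conjugated allylsilane, a weak π-nucleophile that may lose the race against other epoxonium pathways). The fallback sets out from 15 and comes back at 19. The ester of 15 is reduced with iBu2AlH (CH2Cl2, −78 °C) to allylic alcohol F1, which is acetylated (Ac2O, pyridine) to allylic acetate F2; its allylsilane is no longer conjugated and is a much stronger terminator. The same Me3SiOTf cascade gives trimethylsilyl ether F3, hydrolysed on acidic work-up to bicyclic acetate F4. mCPBA gives α-spiro-epoxide F5, and LiAlH4 (epoxide opening plus acetate cleavage) returns triol 19, bypassing 17 and 18.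

**Step 18** (cascade ended by the β-silyloxy enoate; premature desilylation or attack through oxygen may compete). The fallback sets out from 17 and comes back at 27. Ozonolysis of the exocyclic methylene of 17 (O3, CH2Cl2–MeOH, −78 °C; then Me2S) gives keto ester 27 by alkene cleavage in place of a second cascade. No new compound arises.

**Step 26** (Julia–Kocienski union of two partners that are each flanked by two fully substituted carbons; addition may be slower than self-condensation of the tetrazolyl sulfone). The fallback sets out from 19 and comes back at 36, using a classical Julia–Lythgoe sequence. PhSSPh/Bu3P converts 19 into phenyl sulfide F6; Et3SiOTf/2,6-lutidine gives bis-silyl ether F7; mCPBA gives phenyl sulfone F8. n-BuLi (THF, −78 °C) gives lithio sulfone F9, which is smaller and does not self-condense. It adds to aldehyde 34, and the adduct is trapped in the same flask with BzCl as benzoyloxy sulfone F10 (diastereomer mixture). Reductive elimination with sodium amalgam Na(Hg) (Na2HPO4, MeOH–THF, −20 °C) gives alkene 36.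

## Further compounds

F1 | step 9 | (2Z)-5-[(2S,3S)-3-{2-[(2S)-3,3-dimethyloxiran-2-yl]ethyl}-3-methyloxiran-2-yl]-3-[(trimethylsilyl)methyl]pent-2-en-1-ol | C[Si](C)(C)C/C(CC[C@@H]1O[C@@]1(C)CC[C@@H]1OC1(C)C)=C\CO
F2 | step 9 | (2Z)-5-[(2S,3S)-3-{2-[(2S)-3,3-dimethyloxiran-2-yl]ethyl}-3-methyloxiran-2-yl]-3-[(trimethylsilyl)methyl]pent-2-en-1-yl acetate | C[Si](C)(C)C/C(CC[C@@H]1O[C@@]1(C)CC[C@@H]1OC1(C)C)=C\COC(C)=O
F3 | step 9 | {(3S,5aS,6R,9aS)-2,2,5a-trimethyl-7-methylidene-3-[(trimethylsilyl)oxy]decahydro-1-benzoxepin-6-yl}methyl acetate | C[Si](C)(C)O[C@H]1CC[C@]2(C)[C@H](CCC(=C)[C@H]2COC(C)=O)OC1(C)C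
F4 | step 9 | [(3S,5aS,6R,9aS)-3-hydroxy-2,2,5a-trimethyl-7-methylidenedecahydro-1-benzoxepin-6-yl]methyl acetate | O[C@H]1CC[C@]2(C)[C@H](CCC(=C)[C@H]2COC(C)=O)OC1(C)C
F5 | step 9 | [(3S,5aS,6R,7S,9aS)-3-hydroxy-2,2,5a-trimethyloctahydro-2H-spiro[1-benzoxepine-7,2'-oxiran]-6-yl]methyl acetate | O[C@H]1CC[C@]2(C)[C@H](CC[C@]3(OC3)[C@H]2COC(C)=O)OC1(C)C
F0 | step 18 | none | none
F6 | step 26 | (3S,5aS,6S,7S,9aS)-2,2,5a,7-tetramethyl-6-[(phenylsulfanyl)methyl]decahydro-1-benzoxepine-3,7-diol | O[C@H]1CC[C@]2(C)[C@H](CC[C@](C)(O)[C@H]2CSc2ccccc2)OC1(C)C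
F7 | step 26 | (3S,5aS,6S,7S,9aS)-2,2,5a,7-tetramethyl-6-[(phenylsulfanyl)methyl]-3,7-bis[(triethylsilyl)oxy]decahydro-1-benzoxepine | CC[Si](CC)(CC)O[C@H]1CC[C@]2(C)[C@H](CC[C@](C)(O[Si](CC)(CC)CC)[C@H]2CSc2ccccc2)OC1(C)C
F8 | step 26 | (3S,5aS,6S,7S,9aS)-2,2,5a,7-tetramethyl-6-[(phenylsulfonyl)methyl]-3,7-bis[(triethylsilyl)oxy]decahydro-1-benzoxepine | CC[Si](CC)(CC)O[C@H]1CC[C@]2(C)[C@H](CC[C@](C)(O[Si](CC)(CC)CC)[C@H]2CS(=O)(=O)c2ccccc2)OC1(C)C
F9 | step 26 | lithium salt of the α-sulfonyl carbanion of F8 | CC[Si](CC)(CC)O[C@H]1CC[C@]2(C)[C@H](CC[C@](C)(O[Si](CC)(CC)CC)[C@H]2[CH-]S(=O)(=O)c2ccccc2)OC1(C)C.[Li+]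
F10 | step 26 | 1-{(3S,5aS,6R,7R,9aS)-3-(benzyloxy)-2,2,5a,7-tetramethyl-7-[(triethylsilyl)oxy]decahydro-1-benzoxepin-6-yl}-2-(phenylsulfonyl)-2-{(3S,5aS,6S,7S,9aS)-2,2,5a,7-tetramethyl-3,7-bis[(triethylsilyl)oxy]decahydro-1-benzoxepin-6-yl}ethyl benzoate (mixture at the two new centres) | CC[Si](CC)(CC)O[C@H]1CC[C@]2(C)[C@H](CC[C@](C)(O[Si](CC)(CC)CC)[C@H]2C(C(OC(=O)c2ccccc2)[C@H]2[C@]3(C)CC[C@H](OCc4ccccc4)C(C)(C)O[C@H]3CC[C@@]2(C)O[Si](CC)(CC)CC)S(=O)(=O)c2ccccc2)OC1(C)C
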